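**Retrosynthetic overview**
- The last disconnection is at three O-protecting groups: the 5-O-methyl and the 3-O- and 3'-O-benzyl groups of a fully protected flavonol, all removed by BCl3.
- Ring C is the only ring built. The protected flavonol is cut at C4–C4a and O1–C2 into 2,3,4,5-tetramethoxyphenol and a racemic ethyl 2-benzyloxy aroylacetate, joined by an acid-free thermal Mentzer annulation.
- The strategy rests on ring A: C5, C6, C7 and C8 all carry oxygen and none carries hydrogen, so the phenol has a single unsubstituted ring carbon, ortho to its hydroxyl. That carbon becomes C4a and the hydroxyl oxygen becomes O1.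
- The phenol comes from 1,2,3,4-tetramethoxybenzene by ortho-lithiation, borylation and oxidation. The ketoester comes from 3-hydroxy-4,5-dimethoxybenzaldehyde by benzylation, glycolate aldol addition and oxidation (shorter than an acid chloride Claisen route). Rings A and B are bought in; ring C forms in step 5.

Key step: step 5

Remark: the target has no stereocentre. The stereocentres of the aldol adduct and of the ketoester are transient and are carried as mixtures. The three starting materials are taken as commercially available.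

**Route**

Step 1
Reactants: 1 1,2,3,4-tetramethoxybenzene
Product: 4 2,3,4,5-tetramethoxyphenol, via 2,3,4,5-tetramethoxyphenyllithium 2 (not isolated), via dimethyl (2,3,4,5-tetramethoxyphenyl)boronate 3 (not isolated)
Conditions: n-BuLi, TMEDA, THF, 0 °C to rt; B(OMe)3, −78 °C to rt; AcOH, 30% aq. H2O2, 0 °C to rt; under Ar, reductive work-up
Reagents that add atoms: hydrogen peroxide, OO
Why: Directed ortho-lithiation (the two ring hydrogens of 1 are equivalent and each lies ortho to a methoxy group), borate trapping and peroxide oxidation of the arylboronate with 1,2-aryl shift from boron to oxygen is a standard arene-to-phenol sequence, and no stereocentre is formed.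

Step 2
Reactants: 5 3-hydroxy-4,5-dimethoxybenzaldehyde
Product: 6 3-(benzyloxy)-4,5-dimethoxybenzaldehyde
Conditions: BnBr, K2CO3, DMF, 60 °C
Reagents that add atoms: benzyl bromide, BrCc1ccccc1
Why: Williamson ether synthesis on the only phenol of 5, with the aldehyde and the methyl ethers inert to K2CO3 and benzyl bromide.

Step 3
Reactants: 6 3-(benzyloxy)-4,5-dimethoxybenzaldehyde; 7 ethyl 2-(benzyloxy)acetate
Product: 9 ethyl 2-(benzyloxy)-3-[3-(benzyloxy)-4,5-dimethoxyphenyl]-3-hydroxypropanoate as a syn/anti mixture of racemates, via lithium enolate of ethyl benzyloxyacetate 8 (not isolated)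
Conditions: 7, LiN(i-Pr)2 (LDA), THF, −78 °C; then 6, −78 °C; AcOH quench
Reagents that add atoms: none
Why: Glycolate aldol addition of the chelated lithium enolate of an α-alkoxy ester to a non-enolisable aromatic aldehyde; the two new stereocentres (C2 and C3) are formed without control and the mixture is carried on, because C3 is oxidised in step 4 and C2 becomes sp2 in step 5.

Step 4
Reactants: 9 ethyl 2-(benzyloxy)-3-[3-(benzyloxy)-4,5-dimethoxyphenyl]-3-hydroxypropanoate
Product: 10 ethyl 2-(benzyloxy)-3-[3-(benzyloxy)-4,5-dimethoxyphenyl]-3-oxopropanoate (racemic)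
Conditions: Dess–Martin periodinane, CH2Cl2, 0 °C to rt
Reagents that add atoms: none
Why: Dess–Martin oxidation of the secondary benzylic alcohol under neutral conditions removes the carbinol stereocentre and leaves the benzyl ethers, the ester and the enolisable racemic C2 centre untouched.

Step 5
Reactants: 4 2,3,4,5-tetramethoxyphenol; 10 ethyl 2-(benzyloxy)-3-[3-(benzyloxy)-4,5-dimethoxyphenyl]-3-oxopropanoate
Product: 14 3-(benzyloxy)-2-[3-(benzyloxy)-4,5-dimethoxyphenyl]-5,6,7,8-tetramethoxy-4H-chromen-4-one, via aroyl(benzyloxy)ketene 11 (not isolated), via aryl ester 12 (not isolated), via ortho-hydroxyaryl 1,3-diketone 13 (not isolated)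
Conditions: 4 (2 equiv), neat melt, no acid, 240–250 °C, slow Ar stream (EtOH and H2O swept out)
Reagents that add atoms: none
Why: At melt temperature the enol form of 10 expels ethanol to give aroyl(benzyloxy)ketene 11, which phenol 4 traps at oxygen to give aryl ester 12 (which returns to 11 and 4 under the same conditions) and at C6, its only hydrogen-bearing ring carbon, to give the ortho-hydroxyaryl 1,3-diketone 13 irreversibly, forming the C4–C4a bond. The phenol oxygen of 13 then adds to the aroyl carbonyl in a 6-exo-trig closure and water is lost, which forms the O1–C2 bond, closes ring C and places the benzyloxy-bearing ketene carbon at C3. The closest known reaction type is the Mentzer pyrone synthesis, the uncatalysed thermal condensation of electron-rich phenols with ethyl aroylacetates to flavones; a 2-substituted ketoester keeps the one enolisable hydrogen needed for ketene formation. No stereocentre is created and the racemic centre of 10 ends as sp2 C3. The step needs chromone formation in preference to closure in the Pechmann sense to a 4-arylcoumarin, which the absence of acid secures because the ring carbon then meets the ketene carbon and not an activated ketone; regiochemistry needs no control, since 4 offers a single free carbon, made nucleophilic by the ortho hydroxyl, the ortho methoxy and the para methoxy group.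

Step 6
Reactants: 14 3-(benzyloxy)-2-[3-(benzyloxy)-4,5-dimethoxyphenyl]-5,6,7,8-tetramethoxy-4H-chromen-4-one
Product: 15 3,5-dihydroxy-2-(3-hydroxy-4,5-dimethoxyphenyl)-6,7,8-trimethoxy-4H-chromen-4-one (3-demethyldigicitrin)
Conditions: BCl3 (excess), pentamethylbenzene, CH2Cl2, −78 to 0 °C; then MeOH, H2O
Reagents that add atoms: none
Why: BCl3 binds the C4 carbonyl and the peri 5-methoxy oxygen in a six-membered chelate so that chloride removes only that methyl group, while the same Lewis acid cleaves the aryl and the enol benzyl ether with pentamethylbenzene trapping the benzyl cation (chelation-controlled demethylation combined with Lewis acid debenzylation), and at 0 °C or below the five non-chelated methyl ethers should persist.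

**Compound list**

1 | 1,2,3,4-tetramethoxybenzene | COc1ccc(OC)c(OC)c1OC | starting material
2 | 2,3,4,5-tetramethoxyphenyllithium | [Li]c1cc(OC)c(OC)c(OC)c1OC | intermediate
3 | dimethyl (2,3,4,5-tetramethoxyphenyl)boronate (present as its lithium methoxide ate complex) | COB(OC)c1cc(OC)c(OC)c(OC)c1OC | intermediate
4 | 2,3,4,5-tetramethoxyphenol | COc1cc(O)c(OC)c(OC)c1OC | intermediate
5 | 3-hydroxy-4,5-dimethoxybenzaldehyde | COc1cc(C=O)cc(O)c1OC | starting material
6 | 3-(benzyloxy)-4,5-dimethoxybenzaldehyde | COc1cc(C=O)cc(OCc2ccccc2)c1OC | intermediate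
7 | ethyl 2-(benzyloxy)acetate | CCOC(=O)COCc1ccccc1 | starting material
8 | lithium enolate of ethyl 2-(benzyloxy)acetate (geometry of no consequence) | CCOC(O[Li])=COCc1ccccc1 | intermediate
9 | ethyl 2-(benzyloxy)-3-[3-(benzyloxy)-4,5-dimethoxyphenyl]-3-hydroxypropanoate (syn/anti mixture, each racemic) | CCOC(=O)C(OCc1ccccc1)C(O)c1cc(OC)c(OC)c(OCc2ccccc2)c1 | intermediate
10 | ethyl 2-(benzyloxy)-3-[3-(benzyloxy)-4,5-dimethoxyphenyl]-3-oxopropanoate (racemic) | CCOC(=O)C(OCc1ccccc1)C(=O)c1cc(OC)c(OC)c(OCc2ccccc2)c1 | intermediate
11 | 2-(benzyloxy)-3-[3-(benzyloxy)-4,5-dimethoxyphenyl]prop-1-ene-1,3-dione (aroyl(benzyloxy)ketene) | O=C=C(OCc1ccccc1)C(=O)c1cc(OC)c(OC)c(OCc2ccccc2)c1 | intermediate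
12 | 2,3,4,5-tetramethoxyphenyl 2-(benzyloxy)-3-[3-(benzyloxy)-4,5-dimethoxyphenyl]-3-oxopropanoate (racemic) | COc1cc(OC(=O)C(OCc2ccccc2)C(=O)c2cc(OC)c(OC)c(OCc3ccccc3)c2)c(OC)c(OC)c1OC | intermediate
13 | 2-(benzyloxy)-1-[3-(benzyloxy)-4,5-dimethoxyphenyl]-3-(2-hydroxy-3,4,5,6-tetramethoxyphenyl)propane-1,3-dione (racemic) | COc1cc(C(=O)C(OCc2ccccc2)C(=O)c2c(O)c(OC)c(OC)c(OC)c2OC)cc(OCc2ccccc2)c1OC | intermediate
14 | 3-(benzyloxy)-2-[3-(benzyloxy)-4,5-dimethoxyphenyl]-5,6,7,8-tetramethoxy-4H-chromen-4-one | COc1cc(-c2oc3c(OC)c(OC)c(OC)c(OC)c3c(=O)c2OCc2ccccc2)cc(OCc2ccccc2)c1OC | intermediate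
15 | 3,5-dihydroxy-2-(3-hydroxy-4,5-dimethoxyphenyl)-6,7,8-trimethoxy-4H-chromen-4-one (3-demethyldigicitrin) | COc1cc(-c2oc3c(OC)c(OC)c(OC)c(O)c3c(=O)c2O)cc(O)c1OC | target

**Step count**
Total: 6 steps. Longest linear sequence: 5 steps (steps 2, 3, 4, 5, 6 from aldehyde 5). The phenol branch adds step 1.

**Steps most likely to fail**

1. Step 5. Carbon acylation at the single, flanked ring carbon may be outrun by thermal decay of the alkoxy-substituted aroylketene (self-condensation, or hydrolysis by the water formed followed by decarboxylation), by benzyl loss or migration at melt temperature, or by closure in the coumarin sense. The fallback builds ring C from a chalcone and adds the C3 oxygen afterwards; it sets out from phenol 4 and aldehyde 6 and comes back at target 15. Friedel–Crafts acetylation of 4 (AcOH, BF3·OEt2, 90 °C) at the same free carbon should give 1-(2-hydroxy-3,4,5,6-tetramethoxyphenyl)ethanone F1. Claisen–Schmidt condensation of F1 with 6 (KOH, EtOH, rt) should give the (E)-2'-hydroxychalcone F2. Oxidative cyclisation with catalytic I2 in DMSO at 120 °C should give the 3-unsubstituted flavone F3; an Algar–Flynn–Oyamada oxidation is avoided because 6'-methoxychalcones divert to aurones. Dimethyldioxirane in acetone/CH2Cl2 at 0 °C should give the racemic 2,3-epoxide F4, which with catalytic TsOH opens and tautomerises to the 3-hydroxyflavone F5. F5 under the conditions of step 6 should give 15.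

2. Step 6. Demethylation may run on past the chelated 5-methoxy group to the crowded central methoxy groups (C6 or C7 once the 5-oxygen carries boron, or C4' next to the freed 3'-oxygen), or debenzylation may stay incomplete or end in ring benzylation. The fallback separates the two events; it sets out from 14 and comes back at 15. Hydrogenolysis (H2, Pd/C, EtOAc/MeOH, rt) should remove both benzyl groups to give 3-hydroxy-2-(3-hydroxy-4,5-dimethoxyphenyl)-5,6,7,8-tetramethoxy-4H-chromen-4-one F6. AlCl3 in MeCN (rt to 50 °C, aq. HCl work-up), a milder chelation-specific reagent, should then cleave only the 5-methyl ether to give 15.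

3. Step 1. Lithiation may stay incomplete, or the very electron-rich phenol may be oxidised further to a quinone during the peroxide stage. The fallback installs the oxygen through a formyl group; it sets out from 1 and comes back at 4. Vilsmeier–Haack formylation (POCl3, DMF, 80 °C) should give 2,3,4,5-tetramethoxybenzaldehyde F7. Baeyer–Villiger oxidation with mCPBA in CH2Cl2 should give 2,3,4,5-tetramethoxyphenyl formate F8. Methanolysis (K2CO3, MeOH, rt, under Ar) should give 4.

**Further compounds**
F1 | step 5 | 1-(2-hydroxy-3,4,5,6-tetramethoxyphenyl)ethanone | CC(=O)c1c(O)c(OC)c(OC)c(OC)c1OC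
F2 | step 5 | (E)-3-[3-(benzyloxy)-4,5-dimethoxyphenyl]-1-(2-hydroxy-3,4,5,6-tetramethoxyphenyl)prop-2-en-1-one | COc1cc(/C=C/C(=O)c2c(O)c(OC)c(OC)c(OC)c2OC)cc(OCc2ccccc2)c1OC
F3 | step 5 | 2-[3-(benzyloxy)-4,5-dimethoxyphenyl]-5,6,7,8-tetramethoxy-4H-chromen-4-one | COc1cc(-c2cc(=O)c3c(OC)c(OC)c(OC)c(OC)c3o2)cc(OCc2ccccc2)c1OC
F4 | step 5 | 2,3-epoxide of F3, 1a-[3-(benzyloxy)-4,5-dimethoxyphenyl]-3,4,5,6-tetramethoxy-1a,7a-dihydro-7H-oxireno[2,3-b]chromen-7-one (racemic) | COc1cc(C23Oc4c(OC)c(OC)c(OC)c(OC)c4C(=O)C2O3)cc(OCc2ccccc2)c1OC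
F5 | step 5 | 2-[3-(benzyloxy)-4,5-dimethoxyphenyl]-3-hydroxy-5,6,7,8-tetramethoxy-4H-chromen-4-one | COc1cc(-c2oc3c(OC)c(OC)c(OC)c(OC)c3c(=O)c2O)cc(OCc2ccccc2)c1OC
F6 | step 6 | 3-hydroxy-2-(3-hydroxy-4,5-dimethoxyphenyl)-5,6,7,8-tetramethoxy-4H-chromen-4-one | COc1cc(-c2oc3c(OC)c(OC)c(OC)c(OC)c3c(=O)c2O)cc(O)c1OC
F7 | step 1 | 2,3,4,5-tetramethoxybenzaldehyde | COc1cc(C=O)c(OC)c(OC)c1OC
F8 | step 1 | 2,3,4,5-tetramethoxyphenyl formate | COc1cc(OC=O)c(OC)c(OC)c1OC
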